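Substrate still in the feed could not become product, so my ledger of the limiting reagent opened with that entry.

all flasks: free catalyst 0.35 mol%
- larch: substrate 28 mM (fed, over 15 h); temperature 20 °C; run made earlier; the fed solution adds 0.25 times the starting volume
- oak: substrate 44 mM (fed, over 15 h); temperature 35 °C; run made earlier; the fed solution adds 0.25 times the starting volume
- north: substrate 20 mM; temperature 35 °C; everything together at the start, the whole solution of substrate included, so that from the start the volume is larger by 0.25 times the starting volume; time 15 h
- east: substrate 20 mM (fed, over 15 h); temperature 35 °C; the fed solution adds 0.25 times the starting volume; time 15 h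

| run | time / h | product / % | substrate / % |
|---|---|---|---|
| larch | 3.00 | 2 | 21 |
| larch | 10.0 | 3 | 63 |
| larch | 15.0 | 9 | 94 |
| larch | 25.0 | 11 | 85 |
| larch | 40.0 | 17 | 81 |
| oak | 4.00 | 4 | 24 |
| oak | 8.00 | 11 | 43 |
| oak | 10.0 | 10 | 55 |
| oak | 15.0 | 22 | 79 |
| oak | 20.0 | 27 | 73 |

(each reading ± 1.5 percentage points)

- for product the idle complex is counted in
- charges are per starting volume, the dose included; the dosed solution carries all of it
- what was read earlier has a scatter of 1.5 percentage points, one standard deviation
- steps that have been proposed: substrate + free catalyst -> catalyst intermediate A; catalyst intermediate A <-> catalyst intermediate B; catalyst intermediate B -> free catalyst + product; free catalyst + product <-> idle complex; catalyst intermediate B -> spent catalyst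
- percentages count the whole charge, also what has not yet gone in

1. the flask that ends with the higher amount of product, in percent of the substrate charged, or "neither" when 2 percentage points or less lies between them (north / east / neither)
2. final product, as a percentage of the substrate charged, in north
3. final product, as a percentage of the substrate charged, in east

I kept the books on the oak run, in percent of the charge. At 10.0 h the feed had delivered 66.7%, and the readings held 10% as product and 55% as substrate. At 15.0 h the whole charge was in, and they held 22% and 79%. Catalyst forms could hold no more than 0.35 mol%, so these two entries closed the books within the scatter.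

A steady feed therefore takes half the dosing time off the clock of the average mole. I carried this as the exposure, the mean hours that substrate has spent in the flask at a given loading, which for east at the end was 7.50 h. North had 15 h. Oak at 15.0 h had the same exposure as east, so, carrying percent from [substrate] of 44 mM to 20 mM at equal loading, I read 22% for east. Oak had reached 27% at an exposure of 12.5 h. Continuing that reading slope gave north 29.5%, a gap of 7.5 percentage points.

The forecast, with other figures than mine, also chose north: 23% (18% to 30%) for north and 19% (14% to 24%) for east, since north “keeps the catalyst busy throughout”.

The flasks gave 25.8% in north and 18.1% in east, so north won, with both values inside the forecast's ranges.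

    substrate + free catalyst → catalyst intermediate A (k = 0.372 L mol⁻¹ s⁻¹, Ea = 54.0 kJ mol⁻¹)
    catalyst intermediate A ⇌ catalyst intermediate B (K = 0.620, k = 0.201 s⁻¹, Ea = 84.0 kJ mol⁻¹, ΔH = −14.0 kJ mol⁻¹)
    catalyst intermediate B → free catalyst + product (k = 0.0209 s⁻¹, Ea = 86.0 kJ mol⁻¹)
    free catalyst + product ⇌ idle complex, settled at all times (K = 793 L mol⁻¹, ΔH = −43.0 kJ mol⁻¹)
    catalyst intermediate B → spent catalyst (k = 4.97 × 10⁻⁵ s⁻¹, Ea = 99.0 kJ mol⁻¹)
    (constants at 35 °C)

The gap of 7.7 points came from the way the substrate went in: north, charged at the start, gave 25.8%, and the same recipe without that difference, fed as in east, gave 18.1%. At the exposure of 7.50 h, north at 7.50 h held 17.0% product, and east at 15.0 h held 18.1%, so that is the reading to watch. The forecast's choice would fall to neither in a run of 150 h, where north gives 67.9% and east 67.0%.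

In a neighbour of north charged with 1.4 mol% of free catalyst, trading loading against hours as an estimate gives an exposure of 60.0 h at north's loading. That is two more steps, each of the factor 1.51 by which north's product grew from 7.50 h to 15.0 h, or 58.9%, and that neighbour gave 54.6%.

The readings are calculated for an exercise, and the scatter is random.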